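Everything rests on taking apart ring E, the second pyranone, which ties ring D (the central anisole) to ring F (the benzo ring with 5-OH and 7-OH), at C4a–C4, C4–C3 and O1–C2. The cut exploits that C4 is an isolated carbonyl carbon lying between a twofold-symmetric phloroglucinol ring and a C3–C2 pair that maps onto an arylalkyne. In one pot, 2-iodophloroglucinol triacetate, CO and the alkyne are joined, ring E is closed and all five acetates are stripped, so the target emerges directly. The alkyne precursor is a complete 3-arylflavone (rings A, B, C, D) with an ethynyl group para to the ring D methoxy group and both phenols masked as acetates.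

Key step: step 8

Remarks
- Ring letters: A is the benzo ring with 5-OH and 7-OMe. C is its pyranone. B is the 4-hydroxyphenyl group on C2 of ring C. D is the methoxybenzene on C3 of ring C. E is the second pyranone. F is the benzo ring of ring E.
- Assumption: the target has no stereocentre and its SMILES defines no axis, so the C3(ring C)–ring D axis is treated as stereochemically undefined.
- Ring B needs its own building block. 4-(Benzyloxy)benzoyl chloride is chosen so that a single BCl3 operation frees both the 4'-OH and the 5-OH.
- In step 8, triethylamine is the only base while palladium is at work, and diethylamine is added afterwards. All five phenols therefore stay masked during C–C bond formation.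

Step 1
Reactants: 1 phloroglucinol
Product: 2 2-iodobenzene-1,3,5-triol
Conditions: I2 (1.0 equiv), NaHCO3 (1.1 equiv), THF–H2O, 0 °C
Reagents that add atoms: iodine, [I][I]
Why: This is an electrophilic aromatic iodination of a strongly activated ring whose three C–H positions are equivalent, and one equivalent of iodine at 0 °C with bicarbonate as acid scavenger should stop at the monoiodide.

Step 2
Reactants: 2 2-iodobenzene-1,3,5-triol (taken on without storage)
Product: 3 2-iodobenzene-1,3,5-triyl triacetate
Conditions: Ac2O (4 equiv), pyridine, 0 °C → rt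
Reagents that add atoms: acetic anhydride, CC(=O)OC(C)=O
Why: Pyridine-mediated O-acetylation of all three phenols turns the oxidation-prone iodotriol into a stable aryl iodide and installs the masks needed in step 8.

Step 3
Reactants: 4 3,5-dimethoxyphenol; 5 (5-bromo-2-methoxyphenyl)acetic acid
Product: 6 2-(5-bromo-2-methoxyphenyl)-1-(2-hydroxy-4,6-dimethoxyphenyl)ethan-1-one
Conditions: BF3·OEt2 (solvent), 85 °C; aq NaOAc
Reagents that add atoms: none
Why: BF3-promoted Friedel–Crafts acylation of a phenol with an arylacetic acid is the standard entry to 2-hydroxydeoxybenzoins, and it goes to one of the two equivalent positions ortho to the hydroxyl because only there is the ketone stabilised by chelation to the phenolic oxygen.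

Step 4
Reactants: 6 2-(5-bromo-2-methoxyphenyl)-1-(2-hydroxy-4,6-dimethoxyphenyl)ethan-1-one; 7 4-(benzyloxy)benzoyl chloride
Product: 9 2-[4-(benzyloxy)phenyl]-3-(5-bromo-2-methoxyphenyl)-5,7-dimethoxychromen-4-one, via triaryl 1,3-diketone 8 (not isolated)
Conditions: LiN(SiMe3)2 (3.3 equiv), THF, −78 → −10 °C; 7, −78 °C → rt; 1 M HCl; p-TsOH·H2O (cat.), toluene, reflux, removal of water
Reagents that add atoms: none
Why: Excess amide base forms the phenoxide–enolate dianion, which is aroylated at carbon, any O-aroylated material is funnelled to the same diketone enolate by Baker–Venkataraman acyl migration, and acid-catalysed cyclodehydration through the only free phenol then closes ring C.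

Step 5
Reactants: 9 2-[4-(benzyloxy)phenyl]-3-(5-bromo-2-methoxyphenyl)-5,7-dimethoxychromen-4-one
Product: 10 3-(5-bromo-2-methoxyphenyl)-5-hydroxy-2-(4-hydroxyphenyl)-7-methoxychromen-4-one
Conditions: BCl3 (4 equiv), pentamethylbenzene (3 equiv), CH2Cl2, −78 °C → rt; MeOH, 1 M HCl
Reagents that add atoms: none
Why: In this Lewis acid ether cleavage, boron held between the C4 carbonyl and O5 in a six-membered chelate removes the peri methyl group and BCl3 also ionises the benzyl ether, whose cation is trapped by pentamethylbenzene, whereas the 7-methoxy and ring D methoxy groups lack such activation.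

Step 6
Reactants: 10 3-(5-bromo-2-methoxyphenyl)-5-hydroxy-2-(4-hydroxyphenyl)-7-methoxychromen-4-one; 11 trimethylsilylacetylene
Product: 12 5-hydroxy-2-(4-hydroxyphenyl)-7-methoxy-3-{2-methoxy-5-[(trimethylsilyl)ethynyl]phenyl}chromen-4-one
Conditions: PdCl2(PPh3)2 (5 mol %), CuI (10 mol %), 11 (3 equiv), Et3N–DMF, 80 °C, sealed tube
Reagents that add atoms: none
Why: This Sonogashira coupling occurs at the only carbon–halogen bond and is heated because the bromide lies para to a methoxy group, while the phenols sit on remote rings and are tolerated as triethylammonium phenoxides.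

Step 7
Reactants: 12 5-hydroxy-2-(4-hydroxyphenyl)-7-methoxy-3-{2-methoxy-5-[(trimethylsilyl)ethynyl]phenyl}chromen-4-one
Product: 14 4-[5-acetoxy-3-(5-ethynyl-2-methoxyphenyl)-7-methoxy-4-oxochromen-2-yl]phenyl acetate, via diphenol alkyne 13 (not isolated)
Conditions: K2CO3 (3 equiv), MeOH–THF, rt; AcOH, evaporate; Ac2O, pyridine, DMAP (cat.), rt
Reagents that add atoms: acetic anhydride, CC(=O)OC(C)=O
Why: Base-mediated methanolysis of the C(sp)–Si bond and DMAP-catalysed O-acetylation, which also caps the hydrogen-bonded 5-OH, are both routine and leave the chromone and the terminal alkyne untouched.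

Step 8
Reactants: 3 2-iodobenzene-1,3,5-triyl triacetate (1.5 equiv); 14 4-[5-acetoxy-3-(5-ethynyl-2-methoxyphenyl)-7-methoxy-4-oxochromen-2-yl]phenyl acetate; 15 carbon monoxide
Product: 18 CNP0288914.0 (target biflavone), via ynone pentaacetate 16 (not isolated), via diethylamino enaminone 17 (not isolated)
Conditions: PdCl2(PPh3)2 (5 mol %), Et3N (3 equiv), THF, CO (5 bar), 50 °C; vent; Et2NH (20 equiv), 50 °C; 2 M HCl, THF, 50 °C
Reagents that add atoms: none
Why: Zerovalent palladium formed from PdCl2(PPh3)2 inserts into the C–I bond of 3, migratory insertion of CO gives the aroyl–palladium species, and triethylamine-assisted alkynyl transfer from 14 with reductive elimination forges C4a–C4 and C4–C3 in ynone 16, which is a carbonylative Sonogashira coupling. Diethylamine, added only after the gas is vented, aminolyses the five aryl acetates and adds to the β-carbon of the ynone to give enaminone 17, whose ortho phenol displaces the amine by addition–elimination, driven to completion by the acid treatment, to form O1–C2. The closest known chemistry is the palladium-catalysed carbonylative annulation of ortho-iodophenyl acetates with terminal arylalkynes to flavones, run here in two stages in one pot. Ring E closes in a 6-endo sense overall, because the enaminone is electrophilic only at its β-carbon and the 5-exo path to an aurone is therefore shut. Capture of the aroyl–palladium species by the alkyne alone is secured by keeping all five phenols acetylated and by having no N–H amine present in the palladium stage, while copper-free conditions and CO pressure disfavour direct aryl–alkyne coupling. No regiochemical question arises because the two oxygens ortho to C4a of ring F are equivalent, and no stereocentre is formed.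

Compound list
1 | phloroglucinol | Oc1cc(O)cc(O)c1 | starting material
2 | 2-iodobenzene-1,3,5-triol | Oc1cc(O)c(I)c(O)c1 | intermediate
3 | 2-iodobenzene-1,3,5-triyl triacetate | CC(=O)Oc1cc(OC(C)=O)c(I)c(OC(C)=O)c1 | intermediate
4 | 3,5-dimethoxyphenol | COc1cc(O)cc(OC)c1 | starting material
5 | (5-bromo-2-methoxyphenyl)acetic acid | COc1ccc(Br)cc1CC(=O)O | starting material
6 | 2-(5-bromo-2-methoxyphenyl)-1-(2-hydroxy-4,6-dimethoxyphenyl)ethan-1-one | COc1cc(O)c(C(=O)Cc2cc(Br)ccc2OC)c(OC)c1 | intermediate
7 | 4-(benzyloxy)benzoyl chloride | O=C(Cl)c1ccc(OCc2ccccc2)cc1 | starting material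
8 | 1-[4-(benzyloxy)phenyl]-2-(5-bromo-2-methoxyphenyl)-3-(2-hydroxy-4,6-dimethoxyphenyl)propane-1,3-dione (racemic at the enolisable C2, not isolated) | COc1cc(O)c(C(=O)C(C(=O)c2ccc(OCc3ccccc3)cc2)c2cc(Br)ccc2OC)c(OC)c1 | intermediate
9 | 2-[4-(benzyloxy)phenyl]-3-(5-bromo-2-methoxyphenyl)-5,7-dimethoxychromen-4-one | COc1cc(OC)c2c(=O)c(-c3cc(Br)ccc3OC)c(-c3ccc(OCc4ccccc4)cc3)oc2c1 | intermediate
10 | 3-(5-bromo-2-methoxyphenyl)-5-hydroxy-2-(4-hydroxyphenyl)-7-methoxychromen-4-one | COc1cc(O)c2c(=O)c(-c3cc(Br)ccc3OC)c(-c3ccc(O)cc3)oc2c1 | intermediate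
11 | trimethylsilylacetylene | C#C[Si](C)(C)C | starting material
12 | 5-hydroxy-2-(4-hydroxyphenyl)-7-methoxy-3-{2-methoxy-5-[(trimethylsilyl)ethynyl]phenyl}chromen-4-one | COc1cc(O)c2c(=O)c(-c3cc(C#C[Si](C)(C)C)ccc3OC)c(-c3ccc(O)cc3)oc2c1 | intermediate
13 | 3-(5-ethynyl-2-methoxyphenyl)-5-hydroxy-2-(4-hydroxyphenyl)-7-methoxychromen-4-one (not isolated) | COc1cc(O)c2c(=O)c(-c3cc(C#C)ccc3OC)c(-c3ccc(O)cc3)oc2c1 | intermediate
14 | 4-[5-acetoxy-3-(5-ethynyl-2-methoxyphenyl)-7-methoxy-4-oxochromen-2-yl]phenyl acetate | C#Cc1ccc(OC)c(c1)-c1c(-c2ccc(OC(C)=O)cc2)oc2cc(OC)cc(OC(C)=O)c2c1=O | intermediate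
15 | carbon monoxide | [C-]#[O+] | starting material
16 | 2-(3-{3-[5-acetoxy-2-(4-acetoxyphenyl)-7-methoxy-4-oxochromen-3-yl]-4-methoxyphenyl}prop-2-ynoyl)benzene-1,3,5-triyl triacetate (not isolated) | CC(=O)Oc1cc(OC(C)=O)c(C(=O)C#Cc2ccc(OC)c(c2)-c2c(-c3ccc(OC(C)=O)cc3)oc3cc(OC)cc(OC(C)=O)c3c2=O)c(OC(C)=O)c1 | intermediate
17 | 3-{5-[(E)-1-(diethylamino)-3-oxo-3-(2,4,6-trihydroxyphenyl)prop-1-en-1-yl]-2-methoxyphenyl}-5-hydroxy-2-(4-hydroxyphenyl)-7-methoxychromen-4-one (push–pull alkene of labile geometry, not isolated) | CCN(CC)/C(=C/C(=O)c1c(O)cc(O)cc1O)c1ccc(OC)c(c1)-c1c(-c2ccc(O)cc2)oc2cc(OC)cc(O)c2c1=O | intermediate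
18 | CNP0288914.0, 3-[5-(5,7-dihydroxy-4-oxochromen-2-yl)-2-methoxyphenyl]-5-hydroxy-2-(4-hydroxyphenyl)-7-methoxychromen-4-one | COc1cc(O)c2c(=O)c(-c3cc(-c4cc(=O)c5c(O)cc(O)cc5o4)ccc3OC)c(-c3ccc(O)cc3)oc2c1 | target

Total step count: 8.
Longest linear sequence: 6 steps (steps 3 to 8, from 4 and 5). The iodide branch (steps 1 and 2) joins at step 8.

Steps most likely to fail

(a) Step 8.
- What may go wrong: the doubly ortho-substituted aryl–palladium species may couple with the alkyne before CO inserts. The crowded aroyl–palladium species may lose CO again. Acetates may be lost early, which would open the way to ester formation at palladium.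
- Fallback: C4 is brought in preformed, so no CO insertion is needed. The fallback sets out from 14 and comes back at 16.
- Commercial 2,4,6-trihydroxybenzoic acid is peracetylated (Ac2O, pyridine) to 2,4,6-triacetoxybenzoic acid F1. Oxalyl chloride with catalytic DMF in CH2Cl2 converts this into 2,4,6-triacetoxybenzoyl chloride F2.
- An acyl Sonogashira coupling of this chloride with 14 (PdCl2(PPh3)2, CuI, Et3N, THF, rt) should give ynone 16. Compound 16 is then treated with diethylamine and acid exactly as in the second stage of step 8.

(b) Step 4.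
- What may go wrong: crowding at the benzylic carbon may stall the sequence at O-aroylation, or the crowded diketone may undergo retro-Claisen cleavage during the base or acid treatment.
- Fallback: the C3–ring D bond is made last by cross-coupling. The fallback sets out from 7 and comes back at 9.
- Compound 7 and commercial 1-(2-hydroxy-4,6-dimethoxyphenyl)ethanone, under the same LiN(SiMe3)2 and acid protocol, should pass through 1-[4-(benzyloxy)phenyl]-3-(2-hydroxy-4,6-dimethoxyphenyl)propane-1,3-dione F3 to 2-[4-(benzyloxy)phenyl]-5,7-dimethoxychromen-4-one F4.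
- Lithiation at C3 with LiN(i-Pr)2 in THF at −78 °C and an iodine quench give 2-[4-(benzyloxy)phenyl]-3-iodo-5,7-dimethoxychromen-4-one F5.
- Suzuki–Miyaura coupling with commercial (5-bromo-2-methoxyphenyl)boronic acid (Pd(PPh3)4, Na2CO3, DME–H2O, 70 °C) then delivers 9. In this coupling the iodoenone C–I bond reacts ahead of the aryl C–Br bond.

(c) Step 6.
- What may go wrong: oxidative addition into the electron-rich C–Br bond may be slow. The 5-hydroxy-4-keto chelating site may sequester copper. Oxidative homocoupling may use up the volatile silylalkyne.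
- Fallback: a base-free and copper-free Stille coupling. It sets out from 10 and comes back at 13, so the methanolysis part of step 7 is skipped.
- Compound 10 and commercial tributyl(ethynyl)stannane (Pd(PPh3)4, toluene–DMF, 100 °C) should give the terminal alkyne 13 directly, and 13 is acetylated as in step 7.
- New compounds on this way: none F0.

Further compounds
F1 | step 8 | 2,4,6-triacetoxybenzoic acid | CC(=O)Oc1cc(OC(C)=O)c(C(=O)O)c(OC(C)=O)c1
F2 | step 8 | 2,4,6-triacetoxybenzoyl chloride | CC(=O)Oc1cc(OC(C)=O)c(C(=O)Cl)c(OC(C)=O)c1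
F3 | step 4 | 1-[4-(benzyloxy)phenyl]-3-(2-hydroxy-4,6-dimethoxyphenyl)propane-1,3-dione | COc1cc(O)c(C(=O)CC(=O)c2ccc(OCc3ccccc3)cc2)c(OC)c1
F4 | step 4 | 2-[4-(benzyloxy)phenyl]-5,7-dimethoxychromen-4-one | COc1cc(OC)c2c(=O)cc(-c3ccc(OCc4ccccc4)cc3)oc2c1
F5 | step 4 | 2-[4-(benzyloxy)phenyl]-3-iodo-5,7-dimethoxychromen-4-one | COc1cc(OC)c2c(=O)c(I)c(-c3ccc(OCc4ccccc4)cc3)oc2c1
F0 | step 6 | none | none
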